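**Plan**

Ring atoms are lettered Ca (CH carrying the hydroxypentenyl chain), Cb (quaternary carbon), Cc (CHBr), Cd and Ce (CH2), Cf (ring carbinol carbon).
Retrosynthesis: the tertiary carbinol Cf(CH3)(OH) beside the methylene Ce is read as a hydrated trisubstituted olefin Ce=Cf. The cyclohexene so revealed has Cb and Cc on the two sp3 carbons opposite the double bond, which is the Diels–Alder pattern, so the ring bonds Ca–Cb and Cc–Cd are cut together into a Ca=Cf–Ce=Cd diene and a Cb=Cc bromoalkene. The (E)-CH=CH–C(CH3)2OH olefin is then cut by cross-metathesis, the Cb methyl is traced back to the formyl group that activates the dienophile, and the diene is traced back to (S)-linalool.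
Forward: (S)-linalool is silylated, oxidised at its E-methyl group and methylenated to the diene (steps 1–3); propargyl alcohol gives (Z)-2-allyl-3-bromoacrolein (steps 4–5); the cycloaddition closes the only ring (step 6); then CHO to CH3 (steps 7–8), epoxidation and hydride opening (steps 9–10), cross-metathesis (step 11) and desilylation (step 12).
Stereochemistry: the side-chain carbinol centre is bought with linalool. Ca, Cb and Cc are set in one event: relative configuration from the E diene, the Z enal and endo-formyl approach, absolute configuration from a chiral oxazaborolidinium catalyst. Cf is relayed by substrate control in the epoxidation.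

Key step: step 6

Assumption: the sense of induction of the oxazaborolidinium catalyst on the α,β-disubstituted enal 11 is taken to follow the model for 2-substituted acroleins (formyl C–H···O contact, s-trans enal, one face screened by an aryl group); the (S)-diphenylprolinol-derived catalyst is written, and its equally available antipode is to be used if the exposed face proves to be the other one.

**Route**

Step 1
Reactants: 1 (S)-linalool, (3S)-3,7-dimethylocta-1,6-dien-3-ol (commercial)
Product: 2 triethyl{[(3S)-3,7-dimethylocta-1,6-dien-3-yl]oxy}silane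
Conditions: TESOTf, 2,6-lutidine, CH2Cl2, −78 to 0 °C
Reagents that add atoms: triethylsilyl trifluoromethanesulfonate, CC[Si](CC)(CC)OS(=O)(=O)C(F)(F)F
Why: Silylation of a hindered tertiary alcohol with a silyl triflate and a hindered pyridine base is standard, and the ether keeps the tertiary allylic oxygen from binding or ionising under the acidic cycloaddition and shields the neighbouring vinyl group in the later metathesis; no stereocentre is touched.

Step 2
Reactants: 2 triethyl{[(3S)-3,7-dimethylocta-1,6-dien-3-yl]oxy}silane
Product: 4 (2E,6S)-2,6-dimethyl-6-(triethylsilyloxy)octa-2,7-dienal, via allylic alcohol 3 (not isolated)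
Conditions: SeO2 (cat.), t-BuOOH, salicylic acid (cat.), CH2Cl2, rt; then MnO2, CH2Cl2, rt
Reagents that add atoms: tert-butyl hydroperoxide, CC(C)(C)OO; selenium dioxide, O=[Se]=O
Why: Riley allylic oxidation (ene reaction, then [2,3]-sigmatropic shift) attacks the E-methyl group of a 2-methylalk-2-ene selectively, and MnO2 then converges alcohol 3 and any aldehyde already formed onto the single E-enal without touching the isolated vinyl group.

Step 3
Reactants: 4 (2E,6S)-2,6-dimethyl-6-(triethylsilyloxy)octa-2,7-dienal
Product: 5 triethyl{[(3S,6E)-3,7-dimethylnona-1,6,8-trien-3-yl]oxy}silane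
Conditions: Ph3PCH3Br, KOtBu, THF, 0 °C to rt
Reagents that add atoms: methyltriphenylphosphonium bromide, C[P+](c1ccccc1)(c1ccccc1)c1ccccc1.[Br-]
Why: Wittig methylenation of the enal by the non-stabilised ylide should give the terminal 1,3-diene by 1,2-addition and leave the E geometry of the trisubstituted double bond unchanged.

Step 4
Reactants: 6 propargyl alcohol (prop-2-yn-1-ol); 7 allylmagnesium bromide
Product: 10 (2Z)-2-(bromomethylidene)pent-4-en-1-ol, via bromomagnesium propargyl alkoxide 8 (not isolated), via alkenylmagnesium chelate 9 (not isolated)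
Conditions: 7 (2.3 equiv), CuI (cat.), Et2O, 0 °C to rt; then NBS, THF, −78 to 0 °C; aq. NH4Cl
Reagents that add atoms: N-bromosuccinimide, O=C1CCC(=O)N1Br
Why: Copper-catalysed anti-carbomagnesiation of a propargylic alkoxide places the allyl group on the inner alkyne carbon and magnesium on the terminal carbon cis to the CH2O group within a five-membered chelate, and electrophilic bromination of the alkenyl–magnesium bond proceeds with retention, so bromine should end cis to the hydroxymethyl group.

Step 5
Reactants: 10 (2Z)-2-(bromomethylidene)pent-4-en-1-ol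
Product: 11 (2Z)-2-(bromomethylidene)pent-4-enal
Conditions: MnO2, CH2Cl2, rt, dark; used at once
Reagents that add atoms: none
Why: Oxidation of a primary allylic alcohol with activated MnO2 is mild and neutral and should keep the Z geometry (bromine cis to the formyl group) that the cycloaddition needs.

Step 6
Reactants: 5 triethyl{[(3S,6E)-3,7-dimethylnona-1,6,8-trien-3-yl]oxy}silane; 11 (2Z)-2-(bromomethylidene)pent-4-enal
Product: 12 (1S,2R,6S)-6-bromo-3-methyl-2-[(3S)-3-methyl-3-(triethylsilyloxy)pent-4-en-1-yl]-1-(prop-2-en-1-yl)cyclohex-3-ene-1-carbaldehyde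
Conditions: (S)-3,3-diphenyl-1-(2-methylphenyl)tetrahydro-1H,3H-pyrrolo[1,2-c][1,3,2]oxazaborole·Tf2NH (20 mol%), 11 (1.5 equiv), CH2Cl2, −78 to −40 °C
Reagents that add atoms: none
Why: The N-protonated oxazaborolidine binds the formyl oxygen of 11 and lowers its LUMO, and the s-trans enal then adds to the s-cis diene of 5 in a concerted, asynchronous [4+2] cycloaddition in which the CH2 terminus Cd bonds ahead to the bromine-bearing β-carbon Cc; the closest known reaction type is the enantioselective Diels–Alder reaction of 2-substituted acroleins with acyclic 1,3-dienes under chiral oxazaborolidinium catalysis. The one carbocycle of the target is closed here by intermolecular suprafacial–suprafacial [4+2] cycloaddition, both ring bonds (Ca–Cb and Cc–Cd) forming in the same event. The relative configuration of Ca and Cb follows from the E geometry of the diene terminus combined with endo placement of the formyl group (side chain cis to CHO, the future methyl group), and that of Cc from the Z geometry of the enal (Br cis to CHO). The absolute configuration of all three centres comes from the catalyst, which screens one face of the bound enal so that the diene adds to the Si face of the α-carbon; the carbinol centre of 5, three atoms from the diene, is not expected to interfere. Regioselectivity is needed and is secured by the alkyl substituent on the diene terminus Ca, which directs that terminus to the α-carbon as in the cycloadditions of 1-vinylcycloalkenes, and by the unhindered Cd terminus that leads bond formation; endo selectivity is needed and rests on the formyl group being the only π-acceptor of the dienophile.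

Step 7
Reactants: 12 (1S,2R,6S)-6-bromo-3-methyl-2-[(3S)-3-methyl-3-(triethylsilyloxy)pent-4-en-1-yl]-1-(prop-2-en-1-yl)cyclohex-3-ene-1-carbaldehyde
Product: 13 (E)-N-tosylhydrazone of aldehyde 12 (ring and side-chain configuration unchanged)
Conditions: TsNHNH2, THF/EtOH, rt to 40 °C
Reagents that add atoms: 4-methylbenzenesulfonohydrazide, Cc1ccc(cc1)S(=O)(=O)NN
Why: Condensation of an aldehyde with tosylhydrazide is reliable even next to a quaternary carbon, and because Cb carries no hydrogen neither epimerisation nor loss of the β-bromine by elimination can occur.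

Step 8
Reactants: 13 (E)-N-tosylhydrazone of aldehyde 12
Product: 16 (4S,5S,6R)-4-bromo-1,5-dimethyl-6-[(3S)-3-methyl-3-(triethylsilyloxy)pent-4-en-1-yl]-5-(prop-2-en-1-yl)cyclohex-1-ene, via N-boryl hydrazide 14 (not isolated), via alkyldiazene 15 (not isolated)
Conditions: catecholborane, CHCl3, 0 °C; then NaOAc·3H2O, 60 °C
Reagents that add atoms: none
Why: Hydroboration of the C=N bond by catecholborane followed by acetate-induced loss of sulfinate gives the monoalkyl diazene, which extrudes N2 to leave the methyl group (reductive deoxygenation of a tosylhydrazone, a mild Wolff–Kishner-type reduction) under conditions that should spare the secondary bromide, the silyl ether and the unactivated olefins; the ring stereocentres are untouched.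

Step 9
Reactants: 16 (4S,5S,6R)-4-bromo-1,5-dimethyl-6-[(3S)-3-methyl-3-(triethylsilyloxy)pent-4-en-1-yl]-5-(prop-2-en-1-yl)cyclohex-1-ene
Product: 17 (1R,2S,3S,4S,6S)-4-bromo-1,3-dimethyl-2-[(3S)-3-methyl-3-(triethylsilyloxy)pent-4-en-1-yl]-3-(prop-2-en-1-yl)-7-oxabicyclo[4.1.0]heptane
Conditions: mCPBA, NaHCO3, CH2Cl2, −20 to 0 °C
Reagents that add atoms: 3-chloroperoxybenzoic acid, OOC(=O)c1cccc(Cl)c1
Why: Prilezhaev epoxidation picks the trisubstituted ring olefin over the two monosubstituted ones, and the peracid should approach the face opposite the axial methyl group on Cb, the side chain on Ca and the bromine on Cc (all on one face, the other face carrying only the equatorial allyl group), so that the new C–O bonds at Ce and Cf lie trans to them.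

Step 10
Reactants: 17 (1R,2S,3S,4S,6S)-4-bromo-1,3-dimethyl-2-[(3S)-3-methyl-3-(triethylsilyloxy)pent-4-en-1-yl]-3-(prop-2-en-1-yl)-7-oxabicyclo[4.1.0]heptane
Product: 18 (1S,2S,3S,4S)-4-bromo-1,3-dimethyl-2-[(3S)-3-methyl-3-(triethylsilyloxy)pent-4-en-1-yl]-3-(prop-2-en-1-yl)cyclohexan-1-ol
Conditions: LiEt3BH, THF, 0 °C to rt; H2O
Reagents that add atoms: none
Why: Reductive epoxide opening by SN2 attack of hydride at the less substituted carbon Ce leaves the C–O bond at Cf intact, so the carbinol configuration is that of the epoxide (hydroxyl equatorial, methyl axial), while the secondary bromide next to a quaternary carbon is shielded from substitution.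

Step 11
Reactants: 18 (1S,2S,3S,4S)-4-bromo-1,3-dimethyl-2-[(3S)-3-methyl-3-(triethylsilyloxy)pent-4-en-1-yl]-3-(prop-2-en-1-yl)cyclohexan-1-ol; 19 2-methylbut-3-en-2-ol
Product: 20 (1S,2S,3S,4S)-4-bromo-3-[(2E)-4-hydroxy-4-methylpent-2-en-1-yl]-1,3-dimethyl-2-[(3S)-3-methyl-3-(triethylsilyloxy)pent-4-en-1-yl]cyclohexan-1-ol
Conditions: 19 (10 equiv), second-generation Grubbs catalyst RuCl2(=CHPh)(H2IMes)(PCy3) (5 mol%), CH2Cl2, 40 °C
Reagents that add atoms: none
Why: Olefin cross-metathesis of the unhindered allyl group with an excess of a tertiary allylic alcohol that barely homodimerises should give the E-disubstituted olefin under steric control, while the vinyl group on the silylated, fully substituted carbinol carbon is too hindered to take part.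

Step 12
Reactants: 20 (1S,2S,3S,4S)-4-bromo-3-[(2E)-4-hydroxy-4-methylpent-2-en-1-yl]-1,3-dimethyl-2-[(3S)-3-methyl-3-(triethylsilyloxy)pent-4-en-1-yl]cyclohexan-1-ol
Product: 21 (1S,2S,3S,4S)-4-bromo-2-[(3S)-3-hydroxy-3-methylpent-4-en-1-yl]-3-[(2E)-4-hydroxy-4-methylpent-2-en-1-yl]-1,3-dimethylcyclohexan-1-ol (target)
Conditions: Bu4NF, THF, 0 °C to rt
Reagents that add atoms: none
Why: Fluoride-mediated cleavage of the triethylsilyl ether under basic, non-ionising conditions should free the tertiary allylic alcohol without endangering the other two tertiary alcohols or the equatorial bromide, which has no antiperiplanar hydrogen for elimination.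

**Compound list**

1 | (S)-linalool, (3S)-3,7-dimethylocta-1,6-dien-3-ol | C=C[C@@](C)(O)CCC=C(C)C | starting material
2 | triethyl{[(3S)-3,7-dimethylocta-1,6-dien-3-yl]oxy}silane | C=C[C@@](C)(O[Si](CC)(CC)CC)CCC=C(C)C | intermediate
3 | (2E,6S)-2,6-dimethyl-6-(triethylsilyloxy)octa-2,7-dien-1-ol (not isolated) | C=C[C@@](C)(O[Si](CC)(CC)CC)CC/C=C(\C)CO | intermediate
4 | (2E,6S)-2,6-dimethyl-6-(triethylsilyloxy)octa-2,7-dienal | C=C[C@@](C)(O[Si](CC)(CC)CC)CC/C=C(\C)C=O | intermediate
5 | triethyl{[(3S,6E)-3,7-dimethylnona-1,6,8-trien-3-yl]oxy}silane | C=C[C@@](C)(O[Si](CC)(CC)CC)CC/C=C(\C)C=C | intermediate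
6 | propargyl alcohol (prop-2-yn-1-ol) | C#CCO | starting material
7 | allylmagnesium bromide | C=CC[Mg]Br | starting material
8 | bromomagnesium prop-2-yn-1-olate (not isolated) | C#CCO[Mg]Br | intermediate
9 | 4-(prop-2-en-1-yl)-2,5-dihydro-1,2-oxamagnesole, the chelated alkenylmagnesium alkoxide (not isolated) | C=CCC1=C[Mg]OC1 | intermediate
10 | (2Z)-2-(bromomethylidene)pent-4-en-1-ol (Br cis to CH2OH) | OC/C(CC=C)=C\Br | intermediate
11 | (2Z)-2-(bromomethylidene)pent-4-enal (Br cis to CHO) | O=C/C(CC=C)=C\Br | intermediate
12 | (1S,2R,6S)-6-bromo-3-methyl-2-[(3S)-3-methyl-3-(triethylsilyloxy)pent-4-en-1-yl]-1-(prop-2-en-1-yl)cyclohex-3-ene-1-carbaldehyde (side chain, CHO and Br mutually cis) | C=C[C@@](C)(O[Si](CC)(CC)CC)CC[C@H]1[C@](C=O)(CC=C)[C@@H](Br)CC=C1C | intermediate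
13 | (E)-N-tosylhydrazone of 12 | C=C[C@@](C)(O[Si](CC)(CC)CC)CC[C@H]1[C@](/C=N/NS(=O)(=O)c2ccc(C)cc2)(CC=C)[C@@H](Br)CC=C1C | intermediate
14 | N-(1,3,2-benzodioxaborol-2-yl)-N-alkyl-N'-tosylhydrazine from 13 (not isolated) | C=C[C@@](C)(O[Si](CC)(CC)CC)CC[C@H]1[C@](CN(B2Oc3ccccc3O2)NS(=O)(=O)c2ccc(C)cc2)(CC=C)[C@@H](Br)CC=C1C | intermediate
15 | monoalkyl diazene RCH2–N=NH from 14 (not isolated) | C=C[C@@](C)(O[Si](CC)(CC)CC)CC[C@H]1[C@](CN=N)(CC=C)[C@@H](Br)CC=C1C | intermediate
16 | (4S,5S,6R)-4-bromo-1,5-dimethyl-6-[(3S)-3-methyl-3-(triethylsilyloxy)pent-4-en-1-yl]-5-(prop-2-en-1-yl)cyclohex-1-ene | C=C[C@@](C)(O[Si](CC)(CC)CC)CC[C@H]1[C@](C)(CC=C)[C@@H](Br)CC=C1C | intermediate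
17 | (1R,2S,3S,4S,6S)-4-bromo-1,3-dimethyl-2-[(3S)-3-methyl-3-(triethylsilyloxy)pent-4-en-1-yl]-3-(prop-2-en-1-yl)-7-oxabicyclo[4.1.0]heptane (epoxide trans to side chain, Cb methyl and Br) | C=C[C@@](C)(O[Si](CC)(CC)CC)CC[C@H]1[C@](C)(CC=C)[C@@H](Br)C[C@@H]2O[C@]12C | intermediate
18 | (1S,2S,3S,4S)-4-bromo-1,3-dimethyl-2-[(3S)-3-methyl-3-(triethylsilyloxy)pent-4-en-1-yl]-3-(prop-2-en-1-yl)cyclohexan-1-ol | C=C[C@@](C)(O[Si](CC)(CC)CC)CC[C@H]1[C@](C)(CC=C)[C@@H](Br)CC[C@]1(C)O | intermediate
19 | 2-methylbut-3-en-2-ol | C=CC(C)(C)O | starting material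
20 | (1S,2S,3S,4S)-4-bromo-3-[(2E)-4-hydroxy-4-methylpent-2-en-1-yl]-1,3-dimethyl-2-[(3S)-3-methyl-3-(triethylsilyloxy)pent-4-en-1-yl]cyclohexan-1-ol | C=C[C@@](C)(O[Si](CC)(CC)CC)CC[C@H]1[C@](C)(C/C=C/C(C)(C)O)[C@@H](Br)CC[C@]1(C)O | intermediate
21 | (1S,2S,3S,4S)-4-bromo-2-[(3S)-3-hydroxy-3-methylpent-4-en-1-yl]-3-[(2E)-4-hydroxy-4-methylpent-2-en-1-yl]-1,3-dimethylcyclohexan-1-ol | C=C[C@@](C)(O)CC[C@H]1[C@](C)(C/C=C/C(C)(C)O)[C@@H](Br)CC[C@]1(C)O | target

**Summary and risks**

Total step count: 12. Longest linear sequence: 10 steps (steps 1–3 and 6–12); the dienophile arm (steps 4–5) is 2 steps.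

Steps most likely to fail:

Step 6. The trisubstituted β-bromo enal may be too weakly activated by the boron Lewis acid, so that the cycloaddition stalls and endo and facial control erode. The fallback is an ionic Diels–Alder reaction under auxiliary control. It sets out from 11: acetalisation with (2R,3R)-butane-2,3-diol (PPTS, benzene, reflux) gives (4R,5R)-2-[(1Z)-1-bromopenta-1,4-dien-2-yl]-4,5-dimethyl-1,3-dioxolane F1. TMSOTf (cat.) in CH2Cl2 at −78 °C opens F1 to the 2-alkoxyallyl (vinyl oxocarbenium) cation, a much stronger dienophile, which should add to diene 5 with the same regio- and endo-sense while the dioxolane stereocentres differentiate the faces (the diol antipode is chosen to match the required face). This gives the dioxolane acetal of the cycloadduct F2, and mild transacetalisation (PPTS, wet acetone) returns aldehyde 12, where the route resumes.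

Step 10. The hydride must reach Ce along a trajectory flanked by the side chain on Ca and the bromine on Cc, so the opening may be slow and reduction of the C–Br bond may compete. The fallback is a radical Markovnikov hydration that bypasses the epoxide. It sets out from 16: Mukaiyama hydration with tris(dipivaloylmethanato)manganese Mn(dpm)3 (cat.), PhSiH3 and O2 in i-PrOH/CH2Cl2 at 0 °C transfers a hydrogen atom to the trisubstituted olefin, and the tertiary radical at Cf should take up O2 from the face opposite the axial methyl group on Cb. The tertiary hydroperoxide F3 formed alongside the alcohol is reduced with PPh3 in the work-up, and the route is rejoined at 18. The monosubstituted olefins, which would give less stable secondary radicals, are expected to react more slowly.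

Step 8. Hydride delivery to the hindered, neopentyl-type hydrazone carbon may be incomplete, or catecholborane may begin to hydroborate the terminal olefins on warming. The fallback is a stepwise deoxygenation through a radical. It sets out from 12: NaBH4 (MeOH, 0 °C) gives the primary alcohol F4; I2, PPh3 and imidazole (toluene, 80 °C; Appel reaction) give the neopentyl iodide F5; Bu3SnH (1.05 equiv) and AIBN in benzene at 80 °C then remove the iodine selectively, because a primary iodide gives up its halogen to a stannyl radical far faster than a secondary bromide, and the route is rejoined at 16.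

Further compounds
F1 | step 6 | (4R,5R)-2-[(1Z)-1-bromopenta-1,4-dien-2-yl]-4,5-dimethyl-1,3-dioxolane | C[C@H]1OC(O[C@@H]1C)/C(CC=C)=C\Br
F2 | step 6 | (4R,5R)-4,5-dimethyl-1,3-dioxolane acetal of aldehyde 12 | C=C[C@@](C)(O[Si](CC)(CC)CC)CC[C@H]1[C@](C2O[C@H](C)[C@@H](C)O2)(CC=C)[C@@H](Br)CC=C1C
F3 | step 10 | tertiary hydroperoxide corresponding to alcohol 18 | C=C[C@@](C)(O[Si](CC)(CC)CC)CC[C@H]1[C@](C)(CC=C)[C@@H](Br)CC[C@]1(C)OO
F4 | step 8 | primary alcohol from reduction of aldehyde 12 | C=C[C@@](C)(O[Si](CC)(CC)CC)CC[C@H]1[C@](CO)(CC=C)[C@@H](Br)CC=C1C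
F5 | step 8 | neopentyl iodide from F4 | C=C[C@@](C)(O[Si](CC)(CC)CC)CC[C@H]1[C@](CI)(CC=C)[C@@H](Br)CC=C1C
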